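| flask | starting material | partner | temperature | remark | time |
|---|---|---|---|---|---|
| alder | 0.020 M | 0.019 M | 110 °C | run made earlier |  |
| oak | 0.010 M | 0.019 M | 110 °C | run made earlier |  |
| east | 0.020 M | 0.0190 M (fed, over 10 h) |  | the addition at 80 °C, then warmed to 110 °C; the feed brings no volume worth counting | 15 h |
| north | 0.020 M | 0.0190 M (in portions, 4, over 10 h) | 110 °C | first portion at the start, last at 10 h | 15 h |
| north-east | 0.020 M (fed, over 10 h) | 0.0190 M | 110 °C | all else is in the flask from the start; the feed brings no volume worth counting | 15 h |
| north-west | 0.020 M | 0.0190 M (fed, over 10 h) | 110 °C | all else is in the flask from the start; the feed brings no volume worth counting | 15 h |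

| run | time / h | target / % |
|---|---|---|
| alder | 1.33 | 37.3 |
| alder | 2.50 | 42.9 |
| alder | 4.00 | 47.0 |
| alder | 5.00 | 47.4 |
| alder | 6.00 | 48.0 |
| alder | 8.00 | 49.2 |
| alder | 10.0 | 49.5 |
| oak | 0.167 | 11.5 |
| oak | 0.500 | 26.1 |
| oak | 0.833 | 33.9 |
| oak | 1.33 | 42.1 |
| oak | 2.00 | 47.2 |
| oak | 2.50 | 49.1 |
| oak | 3.00 | 50.4 |

(scatter of a reading: 0.3 percentage points)

- the earlier runs do not show what temperature does; that part of a forecast is a guess
- a reading or a percentage of target counts all its forms, free or not

1. the best flask by amount of target, in percent of the starting material charged; "all alike" if 1.5 percentage points covers them all (east / north / north-east / north-west / all alike)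
2. amount of target at the end, in percent of the starting material charged, east
3. amount of target at the end, in percent of the starting material charged, north
4. amount of target at the end, in percent of the starting material charged, north-east
5. amount of target at the end, in percent of the starting material charged, north-west

- I began with an easy step. Alder ended at 49.5% target, so it held 0.009900 M target, and with one partner taken per target, 0.009100 M partner stayed.
- I supposed that starting material also dies by itself, first order, without partner. It then splits as partner/(partner + c), a selectivity factor in concentration form. Integrating gives c = (starting material charged − target)/ln(partner charged/partner left).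
- Alder gave the break-even partner level, the partner concentration at which the path to target and the loss run equally fast: 0.01372 M.
- Oak, the second way, gave 0.01609 M, higher than alder's. Oak's last step still added 1.3 percentage points, against alder's 0.3 points. In this formula, a target figure still short of its final value gives too high a level, so I kept alder's value.
- Oak's first reading is a mean over its first interval, during which starting material was already falling. Taking partner at its charged level with the split partner/(partner + c), that reading gave a whole decay constant for starting material of 1.32 h⁻¹, so the loss constant was 0.554 h⁻¹.
- In north-west, the feed of 0.001900 M h⁻¹ over one lifetime of starting material gave a first partner level of 0.003429 M, and so a split of 20.0%.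
- I went round once more: the partner eaten removes from that level a share equal to starting material charged over 4 times the break-even level. This left 0.002179 M partner and 13.7% target for north-west.
- North-east follows alder's integral, so I expected about 49.5%. East stayed a guess, since the runs do not show temperature.
- The forecast said all alike: east 48.5%, north 48.8%, north-east 48.3%, north-west 49.5%, from 47.7% to 51.2%. Its ground was “Dosing therefore changes selectivity little”. My north-west figure differs from it.
- The flasks gave east as best: east 52.5%, north 19.6%, north-east 48.8%, north-west 12.4%, against my 13.7%.

    partner + intermediate C → side product (k = 0.0110 L mol⁻¹ min⁻¹, Ea = 91.0 kJ mol⁻¹)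
    intermediate B → intermediate C (k = 0.00570 min⁻¹, Ea = 124 kJ mol⁻¹)
    starting material + target ⇌ idle adduct, settled at all times (K = 140 L mol⁻¹, ΔH = −40.0 kJ mol⁻¹)
    starting material → intermediate A (k = 0.0100 min⁻¹, Ea = 124 kJ mol⁻¹)
    intermediate A → decomposed reagent (k = 0.00620 min⁻¹, Ea = 126 kJ mol⁻¹)
    starting material + partner → target (k = 0.740 L mol⁻¹ min⁻¹, Ea = 64.0 kJ mol⁻¹)
    starting material ⇌ dormant form (K = 3.00, k = 1.70 × 10⁻⁴ min⁻¹, Ea = 125 kJ mol⁻¹, ΔH = −15.0 kJ mol⁻¹)
    intermediate A → intermediate B (k = 1.70 × 10⁻⁴ min⁻¹, Ea = 129 kJ mol⁻¹)
    (constants at 110 °C)

- The neighbour repeated north-west at 95 °C. With the activation energies above, the break-even level became 0.006369 M and the loss constant 0.113 h⁻¹. Two rounds gave a partner level of 0.003600 M and a split of 36.1%. That flask ended with 60% of its partner unbound and 37.9% target.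

All runs come from a simulation on assumed constants; noise was put on by code.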